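**Retrosynthetic overview**

- The target is reached by global desilylation; the tetrahydrofuran (ring C: O1, C2 aryl, C3 CH2OH, C4 benzyl, C5) is closed last through the C2–O1 bond from a triol, which comes from aldol of an (S)-β-(arylmethyl)-γ-butyrolactone with silylated isovanillin (C2–C3 bond) and hydride reduction.
- The lactone comes from auxiliary-controlled alkylation of a succinate imide with the dihydrobenzofuran-6'-ylmethyl bromide (sets C4); the bromide comes from the trans dihydrobenzofuran ester by functional-group changes.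
- The dihydrofuran (ring B: O1', C2', C3', C3a', C7a') is closed through the C2'–C3' bond by carbenoid C–H insertion of an aryl diazoacetate. The feature used: C3' hangs on C3a', which lies on benzene ring A between C4' (OMe) and C7a' (O1'), so a diazoacetate on C3a' has the O1'–CH2–aryl ether next to it, and the pattern maps onto symmetric 3,5-dimethoxybenzyl alcohol.
- The diazo ester comes from 3,5-dimethoxybenzyl alcohol by lithiation between the methoxy groups and oxalylation, mono-demethylation, Mitsunobu etherification with the vanillin-derived benzyl alcohol, then tosylhydrazone and base.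
- Ring order: ring B (step 8), a temporary butyrolactone (step 15), ring C (step 19).

Key step: step 8

Assumption: the S-configured phthalimido-tert-leucinate catalyst is taken to give the 2R series in benzyl-ether insertions, so its mirror image Rh2(R-PTTL)4 (from D-tert-leucine) is specified for 2'S; if the sense were opposite on this substrate, the S-catalyst would be used with nothing else changed.

Step 1
Reactants: 1 3,5-dimethoxybenzyl alcohol
Product: 2 tert-butyl[(3,5-dimethoxybenzyl)oxy]dimethylsilane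
Conditions: TBSCl, imidazole, DMF, 0→23 °C
Reagents that add atoms: tert-butyldimethylsilyl chloride (TBSCl), CC(C)(C)[Si](C)(C)Cl
Why: Imidazole-promoted silyl ether formation masks the only acidic proton before the metalation and installs the one silyl group that is later removable by mild acid.

Step 2
Reactants: 2 tert-butyl[(3,5-dimethoxybenzyl)oxy]dimethylsilane; 3 dimethyl oxalate
Product: 5 methyl 2-[4-({[tert-butyl(dimethyl)silyl]oxy}methyl)-2,6-dimethoxyphenyl]-2-oxoacetate, via aryllithium 4 (not isolated)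
Conditions: n-BuLi, THF, 0→23 °C; then cannulated into 3 (3 equiv), THF, −78 °C; AcOH
Reagents that add atoms: none
Why: Directed ortho-metalation takes the proton between the two methoxy groups (the most acidic, doubly coordinated site), and inverse addition to excess oxalate at low temperature stops at mono-acylation (nucleophilic acyl substitution) because the tetrahedral adduct survives until the quench.

Step 3
Reactants: 5 methyl 2-[4-({[tert-butyl(dimethyl)silyl]oxy}methyl)-2,6-dimethoxyphenyl]-2-oxoacetate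
Product: 6 methyl 2-[4-({[tert-butyl(dimethyl)silyl]oxy}methyl)-2-hydroxy-6-methoxyphenyl]-2-oxoacetate
Conditions: BCl3 (1.2 equiv), CH2Cl2, −78→−40 °C; then H2O
Reagents that add atoms: none
Why: Chelation-controlled Lewis-acid ether cleavage: BCl3 bridges the ketone oxygen and one flanking methoxy oxygen, chloride removes that methyl group, and the resulting six-membered boron chelate shuts off the second demethylation; the two methoxy groups are equivalent, so there is no regiochemical question.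

Step 4
Reactants: 7 vanillin
Product: 8 3-methoxy-4-[(triisopropylsilyl)oxy]benzaldehyde
Conditions: TIPSCl, imidazole, DMF, 23 °C
Reagents that add atoms: triisopropylsilyl chloride (TIPSCl), CC(C)[Si](Cl)(C(C)C)C(C)C
Why: Phenol silylation; the bulky aryl silyl ether is chosen because it should survive hydride, amide bases, DBU and mild acid up to the last step.

Step 5
Reactants: 8 3-methoxy-4-[(triisopropylsilyl)oxy]benzaldehyde
Product: 9 {3-methoxy-4-[(triisopropylsilyl)oxy]phenyl}methanol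
Conditions: NaBH4, MeOH, 0 °C
Reagents that add atoms: none
Why: Borohydride reduction of an aryl aldehyde to the primary benzylic alcohol.

Step 6
Reactants: 6 methyl 2-[4-({[tert-butyl(dimethyl)silyl]oxy}methyl)-2-hydroxy-6-methoxyphenyl]-2-oxoacetate; 9 {3-methoxy-4-[(triisopropylsilyl)oxy]phenyl}methanol
Product: 10 methyl 2-[4-({[tert-butyl(dimethyl)silyl]oxy}methyl)-2-methoxy-6-({3-methoxy-4-[(triisopropylsilyl)oxy]benzyl}oxy)phenyl]-2-oxoacetate
Conditions: PPh3, DIAD, THF, 0→23 °C
Reagents that add atoms: none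
Why: Mitsunobu etherification: the phenol, made acidic by the ortho keto ester, displaces the alkoxyphosphonium of the primary benzylic alcohol by SN2 under neutral conditions that spare both silyl ethers and avoid a labile para-silyloxybenzyl halide.

Step 7
Reactants: 10 methyl 2-[4-({[tert-butyl(dimethyl)silyl]oxy}methyl)-2-methoxy-6-({3-methoxy-4-[(triisopropylsilyl)oxy]benzyl}oxy)phenyl]-2-oxoacetate
Product: 12 methyl 2-diazo-2-[4-({[tert-butyl(dimethyl)silyl]oxy}methyl)-2-methoxy-6-({3-methoxy-4-[(triisopropylsilyl)oxy]benzyl}oxy)phenyl]acetate, via tosylhydrazone 11 (not isolated)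
Conditions: TsNHNH2, toluene, 80 °C; then DBU, 23 °C
Reagents that add atoms: p-toluenesulfonyl hydrazide, Cc1ccc(cc1)S(=O)(=O)NN
Why: Condensation at the activated keto group of the α-keto ester followed by base-induced loss of sulfinate (Bamford–Stevens-type diazo formation) gives the aryl diazoacetate without a diazo-transfer step.

Step 8
Reactants: 12 methyl 2-diazo-2-[4-({[tert-butyl(dimethyl)silyl]oxy}methyl)-2-methoxy-6-({3-methoxy-4-[(triisopropylsilyl)oxy]benzyl}oxy)phenyl]acetate
Product: 14 methyl (2S,3S)-6-({[tert-butyl(dimethyl)silyl]oxy}methyl)-4-methoxy-2-{3-methoxy-4-[(triisopropylsilyl)oxy]phenyl}-2,3-dihydro-1-benzofuran-3-carboxylate, via cis ester 13 (not isolated)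
Conditions: Rh2(R-PTTL)4 (dirhodium tetrakis[N-phthaloyl-(R)-tert-leucinate], 1 mol %), toluene, −60 °C; then DBU (2 equiv), 23→50 °C
Reagents that add atoms: none
Why: The dirhodium carboxylate expels N2 from 12 to give an electrophilic donor/acceptor carbenoid at the future C3', which inserts into one benzylic C–H bond of the ortho O1'–CH2–aryl group through a three-centre, hydride-transfer-like transition state and so forms the C2'–C3' bond; the closest known reaction type is the asymmetric dirhodium-carboxylate-catalysed intramolecular C–H insertion of ortho-(benzyloxy)aryl diazoacetates to cis-2-aryl-2,3-dihydrobenzofuran-3-carboxylates. Ring B closes in the 1,5-insertion mode (carbenoid carbon, C3a', C7a', O1', CH2), the five-membered closure that such carbenoids prefer. C2' is set by the catalyst: the phthalimido-tert-leucinate ligands let only one of the two enantiotopic benzylic hydrogens reach the carbenoid, and the R-ligand series is chosen to deliver 2'S. C3' is formed cis under kinetic control (13) and is then epimerised by DBU through the ester enolate to the more stable trans ester 14 (3'S as the ester, 3'R after reduction), which leaves C2' untouched. The step needs site selectivity for the O1'–CH2 hydrogens over the C–H bonds of the C4' methoxy group on the other flank and over addition to the pendant arene; the methylene C–H is secondary, benzylic, next to oxygen and para to a silyloxy donor, hence much more hydridic than a methoxy C–H, and the low temperature keeps the stabilised carbenoid discriminating.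

Step 9
Reactants: 14 methyl (2S,3S)-6-({[tert-butyl(dimethyl)silyl]oxy}methyl)-4-methoxy-2-{3-methoxy-4-[(triisopropylsilyl)oxy]phenyl}-2,3-dihydro-1-benzofuran-3-carboxylate
Product: 15 [(2S,3R)-6-({[tert-butyl(dimethyl)silyl]oxy}methyl)-4-methoxy-2-{3-methoxy-4-[(triisopropylsilyl)oxy]phenyl}-2,3-dihydro-1-benzofuran-3-yl]methanol
Conditions: LiAlH4, THF, 0 °C
Reagents that add atoms: none
Why: Hydride reduction of the ester removes the acidic C3' position before any strong base is used; the spatial arrangement is unchanged and only the descriptor at C3' switches to R.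

Step 10
Reactants: 15 [(2S,3R)-6-({[tert-butyl(dimethyl)silyl]oxy}methyl)-4-methoxy-2-{3-methoxy-4-[(triisopropylsilyl)oxy]phenyl}-2,3-dihydro-1-benzofuran-3-yl]methanol
Product: 16 tert-butyl{[(2S,3R)-6-({[tert-butyl(dimethyl)silyl]oxy}methyl)-4-methoxy-2-{3-methoxy-4-[(triisopropylsilyl)oxy]phenyl}-2,3-dihydro-1-benzofuran-3-yl]methoxy}diphenylsilane
Conditions: TBDPSCl, imidazole, DMF, 23 °C
Reagents that add atoms: tert-butyldiphenylsilyl chloride (TBDPSCl), CC(C)(C)[Si](Cl)(c1ccccc1)c1ccccc1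
Why: Silylation of the only free hydroxyl with a group far more acid-stable than the benzylic tert-butyldimethylsilyl ether, which allows step 11.

Step 11
Reactants: 16 tert-butyl{[(2S,3R)-6-({[tert-butyl(dimethyl)silyl]oxy}methyl)-4-methoxy-2-{3-methoxy-4-[(triisopropylsilyl)oxy]phenyl}-2,3-dihydro-1-benzofuran-3-yl]methoxy}diphenylsilane
Product: 17 [(2S,3R)-3-({[tert-butyl(diphenyl)silyl]oxy}methyl)-4-methoxy-2-{3-methoxy-4-[(triisopropylsilyl)oxy]phenyl}-2,3-dihydro-1-benzofuran-6-yl]methanol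
Conditions: PPTS, MeOH/CH2Cl2, 23→40 °C
Reagents that add atoms: none
Why: Acid-catalysed solvolysis removes the primary alkyl tert-butyldimethylsilyl ether chemoselectively, since the tert-butyldiphenylsilyl ether is orders of magnitude slower and aryl silyl ethers are acid-stable.

Step 12
Reactants: 17 [(2S,3R)-3-({[tert-butyl(diphenyl)silyl]oxy}methyl)-4-methoxy-2-{3-methoxy-4-[(triisopropylsilyl)oxy]phenyl}-2,3-dihydro-1-benzofuran-6-yl]methanol
Product: 18 {[(2S,3R)-6-(bromomethyl)-4-methoxy-2-{3-methoxy-4-[(triisopropylsilyl)oxy]phenyl}-2,3-dihydro-1-benzofuran-3-yl]methoxy}(tert-butyl)diphenylsilane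
Conditions: CBr4, PPh3, 2,6-lutidine, CH2Cl2, 0 °C
Reagents that add atoms: carbon tetrabromide, BrC(Br)(Br)Br
Why: Appel bromination converts the benzylic alcohol to the bromide under buffered, near-neutral conditions; the meta-dioxygenated benzylic bromide should be reactive in SN2 but not prone to ionisation.

Step 13
Reactants: 19 4-tert-butoxy-4-oxobutanoic acid; 20 (4S)-4-benzyl-1,3-oxazolidin-2-one
Product: 22 tert-butyl 4-[(4S)-4-benzyl-2-oxo-1,3-oxazolidin-3-yl]-4-oxobutanoate, via mixed pivalic anhydride 21 (not isolated)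
Conditions: PivCl, Et3N, THF, −20 °C; then LiCl, 20, −20→23 °C
Reagents that add atoms: none
Why: N-Acylation of the oxazolidinone through the mixed pivalic anhydride, which is attacked at the less hindered succinyl carbonyl.

Step 14
Reactants: 18 {[(2S,3R)-6-(bromomethyl)-4-methoxy-2-{3-methoxy-4-[(triisopropylsilyl)oxy]phenyl}-2,3-dihydro-1-benzofuran-3-yl]methoxy}(tert-butyl)diphenylsilane; 22 tert-butyl 4-[(4S)-4-benzyl-2-oxo-1,3-oxazolidin-3-yl]-4-oxobutanoate
Product: 23 tert-butyl (3S)-4-[(4S)-4-benzyl-2-oxo-1,3-oxazolidin-3-yl]-3-{[(2S,3R)-3-({[tert-butyl(diphenyl)silyl]oxy}methyl)-4-methoxy-2-{3-methoxy-4-[(triisopropylsilyl)oxy]phenyl}-2,3-dihydro-1-benzofuran-6-yl]methyl}-4-oxobutanoate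
Conditions: 22 (1.5 equiv), NaN(SiMe3)2, THF, −78 °C; then 18, −78→−30 °C
Reagents that add atoms: none
Why: Evans auxiliary alkylation: only the imide α-position is enolised (the tert-butyl ester is far less acidic), and the chelated Z-enolate is attacked by the benzylic bromide on the face away from the auxiliary benzyl group, which sets the future C4 as S.

Step 15
Reactants: 23 tert-butyl (3S)-4-[(4S)-4-benzyl-2-oxo-1,3-oxazolidin-3-yl]-3-{[(2S,3R)-3-({[tert-butyl(diphenyl)silyl]oxy}methyl)-4-methoxy-2-{3-methoxy-4-[(triisopropylsilyl)oxy]phenyl}-2,3-dihydro-1-benzofuran-6-yl]methyl}-4-oxobutanoate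
Product: 25 (4S)-4-{[(2S,3R)-3-({[tert-butyl(diphenyl)silyl]oxy}methyl)-4-methoxy-2-{3-methoxy-4-[(triisopropylsilyl)oxy]phenyl}-2,3-dihydro-1-benzofuran-6-yl]methyl}oxolan-2-one, via hydroxy ester 24 (not isolated)
Conditions: LiBH4, MeOH (1 equiv), THF, 0 °C; aqueous work-up; then TsOH·H2O (10 mol %), toluene, 60 °C
Reagents that add atoms: none
Why: Reductive cleavage of the exocyclic imide carbonyl by LiBH4 (the tert-butyl ester is not reduced) frees the auxiliary and gives the hydroxy ester, which closes to the γ-lactone by acid-catalysed lactonisation without touching the stereocentre.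

Step 16
Reactants: 26 isovanillin
Product: 27 4-methoxy-3-[(triisopropylsilyl)oxy]benzaldehyde
Conditions: TIPSCl, imidazole, DMF, 23 °C
Reagents that add atoms: triisopropylsilyl chloride (TIPSCl), CC(C)[Si](Cl)(C(C)C)C(C)C
Why: Phenol silylation gives a non-enolisable, base-stable aldehyde for the aldol step.

Step 17
Reactants: 25 (4S)-4-{[(2S,3R)-3-({[tert-butyl(diphenyl)silyl]oxy}methyl)-4-methoxy-2-{3-methoxy-4-[(triisopropylsilyl)oxy]phenyl}-2,3-dihydro-1-benzofuran-6-yl]methyl}oxolan-2-one; 27 4-methoxy-3-[(triisopropylsilyl)oxy]benzaldehyde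
Product: 28 (3R,4S)-3-{hydroxy[4-methoxy-3-(triisopropylsilyloxy)phenyl]methyl}-4-{[(2S,3R)-3-({[tert-butyl(diphenyl)silyl]oxy}methyl)-4-methoxy-2-{3-methoxy-4-[(triisopropylsilyl)oxy]phenyl}-2,3-dihydro-1-benzofuran-6-yl]methyl}oxolan-2-one (both carbinol epimers)
Conditions: LiN(SiMe3)2, THF, −78 °C; then 27, −78 °C; AcOH
Reagents that add atoms: none
Why: Lactone enolate aldol addition: the aldehyde approaches the enolate face opposite the neighbouring arylmethyl group, which sets the future C3 trans to it on the lactone; the carbinol centre is formed as a mixture that step 19 erases.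

Step 18
Reactants: 28 (3R,4S)-3-{hydroxy[4-methoxy-3-(triisopropylsilyloxy)phenyl]methyl}-4-{[(2S,3R)-3-({[tert-butyl(diphenyl)silyl]oxy}methyl)-4-methoxy-2-{3-methoxy-4-[(triisopropylsilyl)oxy]phenyl}-2,3-dihydro-1-benzofuran-6-yl]methyl}oxolan-2-one
Product: 29 (2S,3S)-2-{hydroxy[4-methoxy-3-(triisopropylsilyloxy)phenyl]methyl}-3-{[(2S,3R)-3-({[tert-butyl(diphenyl)silyl]oxy}methyl)-4-methoxy-2-{3-methoxy-4-[(triisopropylsilyl)oxy]phenyl}-2,3-dihydro-1-benzofuran-6-yl]methyl}butane-1,4-diol (both carbinol epimers)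
Conditions: LiAlH4, THF, 0 °C
Reagents that add atoms: none
Why: Hydride reduction of the lactone to the 1,4-diol; the aluminium alkoxide of the aldol hydroxyl does not undergo retro-aldol cleavage at this temperature, and no stereocentre is affected.

Step 19
Reactants: 29 (2S,3S)-2-{hydroxy[4-methoxy-3-(triisopropylsilyloxy)phenyl]methyl}-3-{[(2S,3R)-3-({[tert-butyl(diphenyl)silyl]oxy}methyl)-4-methoxy-2-{3-methoxy-4-[(triisopropylsilyl)oxy]phenyl}-2,3-dihydro-1-benzofuran-6-yl]methyl}butane-1,4-diol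
Product: 30 [(2R,3S,4S)-4-{[(2S,3R)-3-({[tert-butyl(diphenyl)silyl]oxy}methyl)-4-methoxy-2-{3-methoxy-4-[(triisopropylsilyl)oxy]phenyl}-2,3-dihydro-1-benzofuran-6-yl]methyl}-2-{4-methoxy-3-[(triisopropylsilyl)oxy]phenyl}oxolan-3-yl]methanol
Conditions: CSA (10 mol %), CH2Cl2, 0 °C; Et3N quench
Reagents that add atoms: none
Why: Acid-catalysed SN1 cycloetherification: both carbinol epimers ionise to the same para-methoxybenzylic cation, which the primary hydroxyl on the arylmethyl-bearing carbon captures in a 5-exo closure (the other hydroxyl could only give an oxetane), and C2 is set R with the aryl group trans to the C3 and C4 substituents because that arrangement avoids eclipsing the neighbouring CH2OH; hydroxyl capture should be much faster than Friedel–Crafts attack by the alkoxy-substituted ring A, so the acid is neutralised as soon as 29 is consumed to prevent re-ionisation of 30.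

Step 20
Reactants: 30 [(2R,3S,4S)-4-{[(2S,3R)-3-({[tert-butyl(diphenyl)silyl]oxy}methyl)-4-methoxy-2-{3-methoxy-4-[(triisopropylsilyl)oxy]phenyl}-2,3-dihydro-1-benzofuran-6-yl]methyl}-2-{4-methoxy-3-[(triisopropylsilyl)oxy]phenyl}oxolan-3-yl]methanol
Product: 31 (2R,3S,4S)-2-(3-hydroxy-4-methoxyphenyl)-3-(hydroxymethyl)-4-{[(2S,3R)-2-(4-hydroxy-3-methoxyphenyl)-3-(hydroxymethyl)-4-methoxy-2,3-dihydro-1-benzofuran-6-yl]methyl}oxolane (CNP0242386.1)
Conditions: Bu4NF, AcOH, THF, 0→23 °C
Reagents that add atoms: none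
Why: Fluoride desilylation removes both aryl triisopropylsilyl ethers and the tert-butyldiphenylsilyl ether in one operation, and the acetic acid buffer keeps the free para-hydroxybenzylic ether of ring B away from base-induced ring opening.

**Compound list**

1 | 3,5-dimethoxybenzyl alcohol | COc1cc(CO)cc(OC)c1 | starting material
2 | tert-butyl[(3,5-dimethoxybenzyl)oxy]dimethylsilane | COc1cc(CO[Si](C)(C)C(C)(C)C)cc(OC)c1 | intermediate
3 | dimethyl oxalate | COC(=O)C(=O)OC | starting material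
4 | [4-({[tert-butyl(dimethyl)silyl]oxy}methyl)-2,6-dimethoxyphenyl]lithium | [Li]c1c(OC)cc(CO[Si](C)(C)C(C)(C)C)cc1OC | intermediate
5 | methyl 2-[4-({[tert-butyl(dimethyl)silyl]oxy}methyl)-2,6-dimethoxyphenyl]-2-oxoacetate | COC(=O)C(=O)c1c(OC)cc(CO[Si](C)(C)C(C)(C)C)cc1OC | intermediate
6 | methyl 2-[4-({[tert-butyl(dimethyl)silyl]oxy}methyl)-2-hydroxy-6-methoxyphenyl]-2-oxoacetate | COC(=O)C(=O)c1c(O)cc(CO[Si](C)(C)C(C)(C)C)cc1OC | intermediate
7 | vanillin | COc1cc(C=O)ccc1O | starting material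
8 | 3-methoxy-4-[(triisopropylsilyl)oxy]benzaldehyde | COc1cc(C=O)ccc1O[Si](C(C)C)(C(C)C)C(C)C | intermediate
9 | {3-methoxy-4-[(triisopropylsilyl)oxy]phenyl}methanol | COc1cc(CO)ccc1O[Si](C(C)C)(C(C)C)C(C)C | intermediate
10 | methyl 2-[4-({[tert-butyl(dimethyl)silyl]oxy}methyl)-2-methoxy-6-({3-methoxy-4-[(triisopropylsilyl)oxy]benzyl}oxy)phenyl]-2-oxoacetate | COC(=O)C(=O)c1c(OC)cc(CO[Si](C)(C)C(C)(C)C)cc1OCc1ccc(O[Si](C(C)C)(C(C)C)C(C)C)c(OC)c1 | intermediate
11 | tosylhydrazone of 10 (methyl 2-aryl-2-[2-(4-methylphenylsulfonyl)hydrazinylidene]acetate) | COC(=O)C(=NNS(=O)(=O)c1ccc(C)cc1)c1c(OC)cc(CO[Si](C)(C)C(C)(C)C)cc1OCc1ccc(O[Si](C(C)C)(C(C)C)C(C)C)c(OC)c1 | intermediate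
12 | methyl 2-diazo-2-[4-({[tert-butyl(dimethyl)silyl]oxy}methyl)-2-methoxy-6-({3-methoxy-4-[(triisopropylsilyl)oxy]benzyl}oxy)phenyl]acetate | COC(=O)C(=[N+]=[N-])c1c(OC)cc(CO[Si](C)(C)C(C)(C)C)cc1OCc1ccc(O[Si](C(C)C)(C(C)C)C(C)C)c(OC)c1 | intermediate
13 | methyl (2S,3R)-6-({[tert-butyl(dimethyl)silyl]oxy}methyl)-4-methoxy-2-{3-methoxy-4-[(triisopropylsilyl)oxy]phenyl}-2,3-dihydro-1-benzofuran-3-carboxylate (cis) | CC(C)(C)[Si](C)(C)OCc1cc(OC)c2c(c1)O[C@H](c1ccc(O[Si](C(C)C)(C(C)C)C(C)C)c(OC)c1)[C@@H]2C(=O)OC | intermediate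
14 | methyl (2S,3S)-6-({[tert-butyl(dimethyl)silyl]oxy}methyl)-4-methoxy-2-{3-methoxy-4-[(triisopropylsilyl)oxy]phenyl}-2,3-dihydro-1-benzofuran-3-carboxylate (trans) | CC(C)(C)[Si](C)(C)OCc1cc(OC)c2c(c1)O[C@H](c1ccc(O[Si](C(C)C)(C(C)C)C(C)C)c(OC)c1)[C@H]2C(=O)OC | intermediate
15 | [(2S,3R)-6-({[tert-butyl(dimethyl)silyl]oxy}methyl)-4-methoxy-2-{3-methoxy-4-[(triisopropylsilyl)oxy]phenyl}-2,3-dihydro-1-benzofuran-3-yl]methanol | CC(C)(C)[Si](C)(C)OCc1cc(OC)c2c(c1)O[C@H](c1ccc(O[Si](C(C)C)(C(C)C)C(C)C)c(OC)c1)[C@H]2CO | intermediate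
16 | tert-butyl{[(2S,3R)-6-({[tert-butyl(dimethyl)silyl]oxy}methyl)-4-methoxy-2-{3-methoxy-4-[(triisopropylsilyl)oxy]phenyl}-2,3-dihydro-1-benzofuran-3-yl]methoxy}diphenylsilane | CC(C)(C)[Si](C)(C)OCc1cc(OC)c2c(c1)O[C@H](c1ccc(O[Si](C(C)C)(C(C)C)C(C)C)c(OC)c1)[C@H]2CO[Si](c1ccccc1)(c1ccccc1)C(C)(C)C | intermediate
17 | [(2S,3R)-3-({[tert-butyl(diphenyl)silyl]oxy}methyl)-4-methoxy-2-{3-methoxy-4-[(triisopropylsilyl)oxy]phenyl}-2,3-dihydro-1-benzofuran-6-yl]methanol | OCc1cc(OC)c2c(c1)O[C@H](c1ccc(O[Si](C(C)C)(C(C)C)C(C)C)c(OC)c1)[C@H]2CO[Si](c1ccccc1)(c1ccccc1)C(C)(C)C | intermediate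
18 | {[(2S,3R)-6-(bromomethyl)-4-methoxy-2-{3-methoxy-4-[(triisopropylsilyl)oxy]phenyl}-2,3-dihydro-1-benzofuran-3-yl]methoxy}(tert-butyl)diphenylsilane | BrCc1cc(OC)c2c(c1)O[C@H](c1ccc(O[Si](C(C)C)(C(C)C)C(C)C)c(OC)c1)[C@H]2CO[Si](c1ccccc1)(c1ccccc1)C(C)(C)C | intermediate
19 | 4-tert-butoxy-4-oxobutanoic acid (mono-tert-butyl succinate) | CC(C)(C)OC(=O)CCC(=O)O | starting material
20 | (4S)-4-benzyl-1,3-oxazolidin-2-one | O=C1N[C@@H](Cc2ccccc2)CO1 | starting material
21 | 4-tert-butoxy-4-oxobutanoic pivalic anhydride | CC(C)(C)OC(=O)CCC(=O)OC(=O)C(C)(C)C | intermediate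
22 | tert-butyl 4-[(4S)-4-benzyl-2-oxo-1,3-oxazolidin-3-yl]-4-oxobutanoate | CC(C)(C)OC(=O)CCC(=O)N1[C@@H](Cc2ccccc2)COC1=O | intermediate
23 | tert-butyl (3S)-4-[(4S)-4-benzyl-2-oxo-1,3-oxazolidin-3-yl]-3-{[(2S,3R)-3-({[tert-butyl(diphenyl)silyl]oxy}methyl)-4-methoxy-2-{3-methoxy-4-[(triisopropylsilyl)oxy]phenyl}-2,3-dihydro-1-benzofuran-6-yl]methyl}-4-oxobutanoate | CC(C)(C)OC(=O)C[C@H](Cc1cc(OC)c2c(c1)O[C@H](c1ccc(O[Si](C(C)C)(C(C)C)C(C)C)c(OC)c1)[C@H]2CO[Si](c1ccccc1)(c1ccccc1)C(C)(C)C)C(=O)N1[C@@H](Cc2ccccc2)COC1=O | intermediate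
24 | tert-butyl (3S)-3-{[(2S,3R)-3-({[tert-butyl(diphenyl)silyl]oxy}methyl)-4-methoxy-2-{3-methoxy-4-[(triisopropylsilyl)oxy]phenyl}-2,3-dihydro-1-benzofuran-6-yl]methyl}-4-hydroxybutanoate | CC(C)(C)OC(=O)C[C@H](Cc1cc(OC)c2c(c1)O[C@H](c1ccc(O[Si](C(C)C)(C(C)C)C(C)C)c(OC)c1)[C@H]2CO[Si](c1ccccc1)(c1ccccc1)C(C)(C)C)CO | intermediate
25 | (4S)-4-{[(2S,3R)-3-({[tert-butyl(diphenyl)silyl]oxy}methyl)-4-methoxy-2-{3-methoxy-4-[(triisopropylsilyl)oxy]phenyl}-2,3-dihydro-1-benzofuran-6-yl]methyl}oxolan-2-one | O=C3C[C@H](Cc1cc(OC)c2c(c1)O[C@H](c1ccc(O[Si](C(C)C)(C(C)C)C(C)C)c(OC)c1)[C@H]2CO[Si](c1ccccc1)(c1ccccc1)C(C)(C)C)CO3 | intermediate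
26 | isovanillin | COc1ccc(C=O)cc1O | starting material
27 | 4-methoxy-3-[(triisopropylsilyl)oxy]benzaldehyde | COc1ccc(C=O)cc1O[Si](C(C)C)(C(C)C)C(C)C | intermediate
28 | (3R,4S)-3-{hydroxy[4-methoxy-3-(triisopropylsilyloxy)phenyl]methyl}-4-{[dihydrobenzofuran-6-yl]methyl}oxolan-2-one, carbinol centre unassigned (both epimers) | O=C3OC[C@@H](Cc1cc(OC)c2c(c1)O[C@H](c1ccc(O[Si](C(C)C)(C(C)C)C(C)C)c(OC)c1)[C@H]2CO[Si](c1ccccc1)(c1ccccc1)C(C)(C)C)[C@@H]3C(O)c1ccc(OC)c(O[Si](C(C)C)(C(C)C)C(C)C)c1 | intermediate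
29 | (2S,3S)-2-{hydroxy[4-methoxy-3-(triisopropylsilyloxy)phenyl]methyl}-3-{[dihydrobenzofuran-6-yl]methyl}butane-1,4-diol, carbinol centre unassigned (both epimers) | OC[C@@H](Cc1cc(OC)c2c(c1)O[C@H](c1ccc(O[Si](C(C)C)(C(C)C)C(C)C)c(OC)c1)[C@H]2CO[Si](c1ccccc1)(c1ccccc1)C(C)(C)C)[C@H](C(O)c1ccc(OC)c(O[Si](C(C)C)(C(C)C)C(C)C)c1)CO | intermediate
30 | [(2R,3S,4S)-4-{[(2S,3R)-3-({[tert-butyl(diphenyl)silyl]oxy}methyl)-4-methoxy-2-{3-methoxy-4-[(triisopropylsilyl)oxy]phenyl}-2,3-dihydro-1-benzofuran-6-yl]methyl}-2-{4-methoxy-3-[(triisopropylsilyl)oxy]phenyl}oxolan-3-yl]methanol | COc1ccc([C@@H]2OC[C@@H](Cc3cc(OC)c4c(c3)O[C@H](c3ccc(O[Si](C(C)C)(C(C)C)C(C)C)c(OC)c3)[C@H]4CO[Si](c3ccccc3)(c3ccccc3)C(C)(C)C)[C@H]2CO)cc1O[Si](C(C)C)(C(C)C)C(C)C | intermediate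
31 | (2R,3S,4S)-2-(3-hydroxy-4-methoxyphenyl)-3-(hydroxymethyl)-4-{[(2S,3R)-2-(4-hydroxy-3-methoxyphenyl)-3-(hydroxymethyl)-4-methoxy-2,3-dihydro-1-benzofuran-6-yl]methyl}oxolane | COc1ccc([C@@H]2OC[C@@H](Cc3cc(OC)c4c(c3)O[C@H](c3ccc(O)c(OC)c3)[C@H]4CO)[C@H]2CO)cc1O | target

**Step count and risks**

Total step count: 20. Longest linear sequence: 16 steps (from 1 through steps 1, 2, 3, 6, 7, 8, 9, 10, 11, 12, 14, 15, 17, 18, 19, 20).

Steps most likely to fail:

1. Step 8 (carbenoid C–H insertion). With both ortho positions of the carbenoid-bearing ring substituted, metal–carbene formation may be slow and the ligand wall may no longer discriminate well between the two enantiotopic benzylic hydrogens. Hydride transfer from the very electron-rich benzylic ether may also become stepwise, with loss of stereochemical fidelity. Fallback: absolute configuration by classical resolution instead of catalyst control. Setting out from 12, closure with achiral Rh2(OAc)4 (CH2Cl2, 23 °C) followed by DBU should give the racemic trans ester F1. LiAlH4 reduction gives the racemic alcohol F2, which is esterified with (S)-2-methoxy-2-phenylacetic acid (DCC, DMAP). The two diastereomeric esters are separated by chromatography or crystallisation, and the ester of the (2S,3R)-alcohol, the (S)-O-methylmandelate F3, is cleaved with LiAlH4. The route is rejoined at 15.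

2. Step 3 (mono-demethylation). BCl3 may also attack the benzylic silyl ether, or remove the second methyl group if the boron chelate is disturbed on warming. Fallback: give up the silyl group at this stage and rely on the acidity difference between the two hydroxyls. Setting out from 5, BCl3 (2.5 equiv, −78→0 °C) followed by brief HCl/MeOH should give the diol F4. The bromide F5 is made from 9 (CBr4, PPh3). Alkylation of F4 with F5 (K2CO3, acetone, 23 °C) should occur at the phenol only and give the benzylic alcohol F6. Silylation (TBSCl, imidazole) rejoins the route at 10, so that step 6 is bypassed.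

3. Step 7 (diazo ester formation). Condensation of tosylhydrazide at a ketone shielded by two ortho alkoxy groups may be sluggish, and the prolonged heating this would need may degrade the silyl ethers or the product diazo ester. Fallback: oxidation of an unsubstituted hydrazone instead of sulfinate elimination. Setting out from 10, the small nucleophile N2H4·H2O (AcOH, EtOH, 0→23 °C) should give the hydrazone F7, and dehydrogenation with activated MnO2 (CH2Cl2, 0 °C) gives the diazo ester. The route is rejoined at 12.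

**Further compounds**

F1 | step 8 | racemic methyl (2S*,3S*)-6-({[tert-butyl(dimethyl)silyl]oxy}methyl)-4-methoxy-2-{3-methoxy-4-[(triisopropylsilyl)oxy]phenyl}-2,3-dihydro-1-benzofuran-3-carboxylate (trans, one enantiomer drawn) | CC(C)(C)[Si](C)(C)OCc1cc(OC)c2c(c1)O[C@H](c1ccc(O[Si](C(C)C)(C(C)C)C(C)C)c(OC)c1)[C@H]2C(=O)OC
F2 | step 8 | racemic [(2S*,3R*)-6-({[tert-butyl(dimethyl)silyl]oxy}methyl)-4-methoxy-2-{3-methoxy-4-[(triisopropylsilyl)oxy]phenyl}-2,3-dihydro-1-benzofuran-3-yl]methanol (trans, one enantiomer drawn) | CC(C)(C)[Si](C)(C)OCc1cc(OC)c2c(c1)O[C@H](c1ccc(O[Si](C(C)C)(C(C)C)C(C)C)c(OC)c1)[C@H]2CO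
F3 | step 8 | [(2S,3R)-6-({[tert-butyl(dimethyl)silyl]oxy}methyl)-4-methoxy-2-{3-methoxy-4-[(triisopropylsilyl)oxy]phenyl}-2,3-dihydro-1-benzofuran-3-yl]methyl (2S)-2-methoxy-2-phenylacetate | CC(C)(C)[Si](C)(C)OCc1cc(OC)c2c(c1)O[C@H](c1ccc(O[Si](C(C)C)(C(C)C)C(C)C)c(OC)c1)[C@H]2COC(=O)[C@@H](OC)c1ccccc1
F4 | step 3 | methyl 2-[2-hydroxy-4-(hydroxymethyl)-6-methoxyphenyl]-2-oxoacetate | COC(=O)C(=O)c1c(O)cc(CO)cc1OC
F5 | step 3 | [4-(bromomethyl)-2-methoxyphenoxy]triisopropylsilane | COc1cc(CBr)ccc1O[Si](C(C)C)(C(C)C)C(C)C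
F6 | step 3 | methyl 2-[4-(hydroxymethyl)-2-methoxy-6-({3-methoxy-4-[(triisopropylsilyl)oxy]benzyl}oxy)phenyl]-2-oxoacetate | COC(=O)C(=O)c1c(OC)cc(CO)cc1OCc1ccc(O[Si](C(C)C)(C(C)C)C(C)C)c(OC)c1
F7 | step 7 | methyl 2-hydrazinylidene-2-[4-({[tert-butyl(dimethyl)silyl]oxy}methyl)-2-methoxy-6-({3-methoxy-4-[(triisopropylsilyl)oxy]benzyl}oxy)phenyl]acetate | COC(=O)C(=NN)c1c(OC)cc(CO[Si](C)(C)C(C)(C)C)cc1OCc1ccc(O[Si](C(C)C)(C(C)C)C(C)C)c(OC)c1
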